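## The problem

Gnetulin (17) is a 2,3-diaryl-1-benzylideneindane. Its five-membered ring is fused at C3a and C7a to resorcinol ring A (hydroxyls on C4 and C6) and carries an exocyclic C1=C8 alkene to ring D (4-hydroxy-3-methoxyphenyl), ring B (3,5-dihydroxyphenyl) on C2 and ring C (4-hydroxy-3-methoxyphenyl) on C3. There are only two stereocentres, C2 and C3, both S and trans to each other, and the alkene is E, with ring D on the side of C2. The two centres are coupled: a substituent on C2 sends a reagent to the opposite face of C3, and once C3 is in place (it is never enolisable) trans is the thermodynamic arrangement at C2, so one absolute stereochemical decision suffices. Six phenols must be carried through and released beside two aryl methyl ethers, which calls for a protecting group that can be removed without touching OMe. The electron-rich arylidene does not tolerate protic acid (the double bond can move into the ring and erase C2, or ring B can attack C8), and C2–H next to a C1 carbonyl is acidic, so basic nucleophiles may enolise instead of adding. The feature that opens the structure is the position of the ring A oxygens: C4 and C6 are ortho and para to C3a but meta to C7a. A cation at C3 is therefore a masked oxocarbenium ion and a C3=C2 styrene on C3a is nucleophilic at C2, while a carbonyl carbon C1 on C7a stays electrophilic and the carbinol it becomes does not ionise.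

## Retrosynthesis

**17 from 16.** The six O–isopropyl bonds of hexa-O-isopropylgnetulin 16 are cut last. Isopropyl is preferred to benzyl (hydrogenolysis would reduce C1=C8) and to silyl (would not survive the acid and organometallic steps), because BCl3 cleaves secondary alkyl aryl ethers at low temperature and leaves the two methyl ethers. The forward step must avoid protic acid on the arylidene.

**16 from 10 and 13.** The C1=C8 bond is cut by a Peterson olefination, through β-hydroxysilane 15, into ketone 10 and benzylsilane 13 (lithiated in the flask to 14). Dehydration of a plain benzyl carbinol could place the double bond in the ring and destroy C2, whereas silicon dictates that the alkene forms between C1 and C8. The precursor 10 has no alkene and only the two ring stereocentres. The forward reaction must add a carbon nucleophile to a hindered, enolisable ketone (hence cerium) and must end at the E alkene (thermodynamic, since ring D avoids the peri C7–H).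

**10 from 8 through 9.** Only functional groups change: the C1 carbonyl goes back to the carbinol and the ring C isopropyl ether to the free phenol. This places at C1 exactly the oxygen that a Prins closure delivers and at ring C the hydroxyl that makes guaiacol a good nucleophile.

**8 from 5 and 6 (key cut).** C1–C2 and the C3–ring C bond are cut together. Neighbouring cuts (C3–C3a by a Nazarov closure, or C2–aryl and C3–aryl one at a time) each remove one bond and at most one controlled centre. This cut removes the five-membered ring, both permanent stereocentres and ring C at once, leaving the flat, achiral stilbene aldehyde 5 and commercial guaiacol 6. The forward reaction needs a chiral acid to choose the face of C2 in the ring closure, anti capture at C3, para-to-hydroxyl selectivity in 6, and ring closure faster than attack of 6 on the aldehyde.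

**5 from 3 and 4.** The aryl–vinyl bond C3a–C3 is cut by a Heck reaction between bromoaldehyde 3 and styrene 4. A Wittig route would need a benzylic phosphonium salt that also carries a free formyl group. The Heck reaction tolerates the aldehyde, gives the E alkene, and draws both halves from one compound. It must work at a bromide flanked by two ortho substituents.

**3 and 4 from 2, and 2 from 1.** Bromination of 2 ortho to the formyl group gives 3, Wittig methylenation of 2 gives 4, and 2 is the bis-isopropyl ether of commercial 3,5-dihydroxybenzaldehyde 1.

**13 from 11 through 12.** The aryl–CH2 bond of 13 is cut by a Kumada coupling of bromide 12 with (trimethylsilyl)methylmagnesium chloride; 12 is the isopropyl ether of commercial 4-bromo-2-methoxyphenol 11. This takes two steps, against four from vanillin via the benzyl chloride.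

## Roads not taken

**Alternative 1:** ring A is built last by aldol aromatisation.
- Cut: C7–C7a. Triketone A2, a 2-arylidenecyclopentanone carrying a 3-oxobutanoyl chain on C3a, would be treated with Mg(OMe)2; the methyl ketone enolate adds to the ring carbonyl C7a and dehydration with enolisation gives tetra-O-isopropylgnetulin A1 with free hydroxyls on C4 and C6.
- Merits: ring A appears with its oxygens unambiguously placed and unprotected, and the arylidene could be installed on a cyclopentanone by a plain aldol condensation. In that last respect this road is better than the late olefination of the enolisable ketone 10.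
- Weak points: the key step forms one bond and no stereocentre, so A2 must already contain C2, C3 and the alkene. A2 is a cross-conjugated enone with an acidic C2–H, and base can epimerise C2 or shift the double bond into the ring. A 1,3,5-tricarbonyl chain can also close through oxygen to a 4-pyranone. Assembly of A2 would be long.
- Comparison: the chosen plan sets against it that its key step makes the ring, two bonds and all controlled centres from a precursor four steps from 1.

**Alternative 2:** pyrone–alkynylboronate Diels–Alder reaction.
- Cut: C3a–C7a and C4–C5. Heating precursor A4, in which a 4-isopropoxy-2-pyranone on C1 is tethered through C2 and C3 to an alkynylboronate, would give an intramolecular cycloaddition and loss of CO2, forming ring A and the five-membered ring of C4-boryl penta-O-isopropyl indane A3. Oxidation of the C4–B bond and de-isopropylation would lead to 17.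
- Merits: two rings and two C–C bonds form in one neutral thermal step, the ring A regiochemistry is fixed by the tether, and no cation is involved. On regiochemical certainty it is better than a capture of guaiacol.
- Weak points: A4 is an open chain that must already carry the syn C2/C3 diaryl pair and the trisubstituted E alkene, made by separate asymmetric chemistry. C2–H (allylic and benzylic) and C3–H (propargylic and benzylic) must survive the high temperature such cycloadditions usually need. The alkynylboronate is prone to protodeboronation, and an extra oxidation step follows.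
- Comparison: the chosen plan sets against it that the stereocentres are created in the key step rather than carried into it, from far simpler precursors.

**Alternative 3:** enantioselective Nazarov closure.
- Cut: C3–C3a. A confined chiral acid would protonate 2-aryl chalcone A6; conrotatory 4π closure onto ring A and protonation at C2 give trans-2,3-diarylindanone A5, which is identical with ketone 10.
- Merits: the racemic form of this closure is well established for 2,3-diarylindanones, every aryl group is placed without any regiochemical question, and A5 needs neither the phenol protection nor the oxidation (steps 6 and 7). In these respects it is as good as or better than the chosen plan.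
- Weak points: the hydroxyallyl cation from A6 is strongly stabilised by the para-alkoxy ring C on C3 and must attack an arene, which is dearomatised in the closure. Such closures usually need strong acid or heat, conditions under which a tight chiral ion pair loses its grip. The catalyst sets only C3.
- Comparison: the chosen plan sets against it a more reactive electrophile (a protonated aldehyde) and a nucleophilic alkene, so no dearomatisation is needed and the closure should run cold. Ring C also enters last as a commercial phenol. The two roads meet at 10.

Key step: step 5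

Assumption: the sense of induction of the confined acid cannot be predicted; whichever catalyst enantiomer proves to give the (2S) series would be used. The C1 hydroxyl of 8 is drawn trans to ring B, and its C1 epimer would be carried on in the same way.

## Route

Step 1
Reactants: 1 3,5-dihydroxybenzaldehyde
Product: 2 3,5-diisopropoxybenzaldehyde
Conditions: 2-bromopropane, K2CO3, DMF, 60 °C
Reagents that add atoms: 2-bromopropane, CC(C)Br
Why: Williamson etherification of both phenols; the aldehyde is inert to carbonate, and isopropyl is chosen because BCl3 later removes it beside aryl methyl ethers.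

Step 2
Reactants: 2 3,5-diisopropoxybenzaldehyde
Product: 3 2-bromo-3,5-diisopropoxybenzaldehyde
Conditions: NBS, MeCN, 0 °C → rt
Reagents that add atoms: N-bromosuccinimide, O=C1CCC(=O)N1Br
Why: Electrophilic aromatic bromination; C2 is ortho to one and para to the other isopropoxy group, while C4 between the two isopropoxy groups is shielded, so monobromination next to the formyl group is expected.

Step 3
Reactants: 2 3,5-diisopropoxybenzaldehyde
Product: 4 3,5-diisopropoxystyrene
Conditions: Ph3PCH3Br, KOt-Bu, THF, 0 °C → rt
Reagents that add atoms: methyltriphenylphosphonium bromide, C[P+](c1ccccc1)(c1ccccc1)c1ccccc1.[Br-]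
Why: Wittig methylenation of an aromatic aldehyde with the non-stabilised ylide.

Step 4
Reactants: 3 2-bromo-3,5-diisopropoxybenzaldehyde; 4 3,5-diisopropoxystyrene
Product: 5 2-[(E)-2-(3,5-diisopropoxyphenyl)ethenyl]-3,5-diisopropoxybenzaldehyde
Conditions: Pd(OAc)2 (5 mol %), P(o-tol)3 (10 mol %), Et3N, DMF, 100 °C
Reagents that add atoms: none
Why: Heck reaction; the ortho formyl group assists oxidative addition to zerovalent palladium, the aryl group adds to the terminal alkene carbon, and syn β-hydride elimination gives the E stilbene with the aldehyde untouched.

Step 5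
Reactants: 5 2-[(E)-2-(3,5-diisopropoxyphenyl)ethenyl]-3,5-diisopropoxybenzaldehyde; 6 guaiacol (2-methoxyphenol)
Product: 8 (1S,2S,3S)-2-(3,5-diisopropoxyphenyl)-3-(4-hydroxy-3-methoxyphenyl)-4,6-diisopropoxyindan-1-ol, via C3 indanyl cation 7 (not isolated)
Conditions: chiral imidodiphosphorimidate [(ArBINOL)P(=NSO2CF3)–NH–P(=NSO2CF3)(ArBINOL), ArBINOL = 3,3′-bis[3,5-bis(trifluoromethyl)phenyl]-1,1′-binaphthalene-2,2′-diolate] (5 mol %, enantiomer chosen for the configuration of 8), guaiacol (3 equiv), CHCl3, −40 °C
Reagents that add atoms: none
Why: Proposed new method: the confined acid protonates the formyl oxygen of 5, C2 of the donor-substituted styrene attacks C1 to form C1–C2, and the resulting C3 cation 7, stabilised as an oxocarbenium ion by the C4 and C6 isopropoxy groups and paired with the chiral anion, is captured by guaiacol through its position para to the hydroxyl to form the C3–ring C bond and return the proton. The closest known reaction types are acid-promoted Prins and Friedel–Crafts cascades of alkenyl benzaldehydes, the closures of ortho-styryl benzylic cations with external capture, and Prins and Nazarov cyclisations catalysed by imidodiphosphorimidates; new is the union of an enantioselective closure of this kind with capture by an external arene. The five-membered ring closes exo at the carbonyl and endo at the alkene, equivalent to a conrotatory 4π closure of a 1-hydroxypentadienyl cation whose central double bond is C7a–C3a of ring A, and attack by C3 would give a four-membered ring, so only one mode exists. C2 (S) is set in this C–C bond formation by the sense of rotation that the anion, hydrogen-bonded to the hydroxycarbenium ion, imposes. C1 follows from the carbonyl rotamer (oxygen turned away from the styryl group ends trans to ring B, which sits on the outside of the E alkene) and is removed in step 7, so either C1 epimer serves. C3 (S) is set by the substrate, since guaiacol approaches the planar cation anti to ring B on C2 and gives the 2,3-trans product. The step needs ring closure to outrun intermolecular hydroxyalkylation of guaiacol (secured by proximity and the strongly nucleophilic C2), para-to-hydroxyl regiochemistry (the free OH is the stronger donor and can hydrogen-bond to the anion), and a product that does not re-ionise (C7a is meta to both ring A oxygens).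

Step 6
Reactants: 8 (1S,2S,3S)-2-(3,5-diisopropoxyphenyl)-3-(4-hydroxy-3-methoxyphenyl)-4,6-diisopropoxyindan-1-ol
Product: 9 (1S,2S,3S)-2-(3,5-diisopropoxyphenyl)-3-(4-isopropoxy-3-methoxyphenyl)-4,6-diisopropoxyindan-1-ol
Conditions: 2-bromopropane, K2CO3, DMF, 50 °C
Reagents that add atoms: 2-bromopropane, CC(C)Br
Why: Williamson etherification of the only phenol; carbonate does not deprotonate the secondary C1 alcohol, and masking the guaiacol-type phenol protects it from the oxidant of step 7 and the organometallic of step 10.

Step 7
Reactants: 9 (1S,2S,3S)-2-(3,5-diisopropoxyphenyl)-3-(4-isopropoxy-3-methoxyphenyl)-4,6-diisopropoxyindan-1-ol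
Product: 10 (2S,3S)-2-(3,5-diisopropoxyphenyl)-3-(4-isopropoxy-3-methoxyphenyl)-4,6-diisopropoxyindan-1-one
Conditions: Dess–Martin periodinane, CH2Cl2, 0 °C → rt
Reagents that add atoms: none
Why: Dess–Martin oxidation of a secondary benzylic alcohol, in which both C1 epimers converge; C2 becomes enolisable, but with C3 fixed the trans ketone is the thermodynamic isomer, so enantiopurity is not at risk.

Step 8
Reactants: 11 4-bromo-2-methoxyphenol
Product: 12 4-bromo-2-methoxy-1-(propan-2-yloxy)benzene
Conditions: 2-bromopropane, K2CO3, DMF, 60 °C
Reagents that add atoms: 2-bromopropane, CC(C)Br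
Why: Williamson etherification of the phenol.

Step 9
Reactants: 12 4-bromo-2-methoxy-1-(propan-2-yloxy)benzene
Product: 13 [(4-isopropoxy-3-methoxyphenyl)methyl]trimethylsilane
Conditions: Me3SiCH2MgCl, NiCl2(dppp) (3 mol %), THF, reflux
Reagents that add atoms: (trimethylsilyl)methylmagnesium chloride, C[Si](C)(C)C[Mg]Cl
Why: Kumada coupling of an unhindered aryl bromide with a Grignard reagent that has no β-hydrogen.

Step 10
Reactants: 13 [(4-isopropoxy-3-methoxyphenyl)methyl]trimethylsilane; 10 (2S,3S)-2-(3,5-diisopropoxyphenyl)-3-(4-isopropoxy-3-methoxyphenyl)-4,6-diisopropoxyindan-1-one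
Product: 15 (1R,2S,3S)-1-[(4-isopropoxy-3-methoxyphenyl)(trimethylsilyl)methyl]-2-(3,5-diisopropoxyphenyl)-3-(4-isopropoxy-3-methoxyphenyl)-4,6-diisopropoxyindan-1-ol (both epimers at the silyl-bearing carbon), via lithiated benzylsilane 14 (not isolated)
Conditions: 13, s-BuLi, TMEDA, THF, −78 °C; anhydrous CeCl3, −78 °C; then 10, −78 → −20 °C; aq NH4Cl
Reagents that add atoms: none
Why: Addition stage of a Peterson olefination; silicon directs lithiation to the benzylic carbon, and CeCl3 lowers the basicity of the carbanion so that it adds to the enolisable ketone, expected anti to ring B on C2. Both new centres (C1 and C8) disappear in step 11.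

Step 11
Reactants: 15 (1R,2S,3S)-1-[(4-isopropoxy-3-methoxyphenyl)(trimethylsilyl)methyl]-2-(3,5-diisopropoxyphenyl)-3-(4-isopropoxy-3-methoxyphenyl)-4,6-diisopropoxyindan-1-ol
Product: 16 hexa-O-isopropylgnetulin [(2S,3S)-1-[(E)-4-isopropoxy-3-methoxybenzylidene]-2-(3,5-diisopropoxyphenyl)-3-(4-isopropoxy-3-methoxyphenyl)-4,6-diisopropoxyindane]
Conditions: KH, THF, 0 °C → rt; then I2 (5 mol %), toluene, 60 °C
Reagents that add atoms: none
Why: Peterson syn-elimination of the potassium β-silyl alkoxide places the double bond between C1 and C8 and nowhere else, without acid; catalytic iodine then equilibrates the geometric isomers to the E alkene, in which ring D avoids the peri C7–H.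

Step 12
Reactants: 16 hexa-O-isopropylgnetulin
Product: 17 gnetulin [(2S,3S)-2-(3,5-dihydroxyphenyl)-1-[(E)-4-hydroxy-3-methoxybenzylidene]-3-(4-hydroxy-3-methoxyphenyl)indane-4,6-diol]
Conditions: BCl3, CH2Cl2, −78 → 0 °C; then H2O
Reagents that add atoms: none
Why: Lewis acid cleavage of aryl isopropyl ethers, whose secondary alkyl–oxygen bond breaks far more readily than that of the two methyl ethers; no protic acid is present before the quench, so the arylidene and the stereocentres should be untouched.

## Compound list

1 | 3,5-dihydroxybenzaldehyde | O=Cc1cc(O)cc(O)c1 | starting material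
2 | 3,5-diisopropoxybenzaldehyde | O=Cc1cc(OC(C)C)cc(OC(C)C)c1 | intermediate
3 | 2-bromo-3,5-diisopropoxybenzaldehyde | O=Cc1cc(OC(C)C)cc(OC(C)C)c1Br | intermediate
4 | 3,5-diisopropoxystyrene | C=Cc1cc(OC(C)C)cc(OC(C)C)c1 | intermediate
5 | 2-[(E)-2-(3,5-diisopropoxyphenyl)ethenyl]-3,5-diisopropoxybenzaldehyde | O=Cc1cc(OC(C)C)cc(OC(C)C)c1/C=C/c1cc(OC(C)C)cc(OC(C)C)c1 | intermediate
6 | guaiacol (2-methoxyphenol) | COc1ccccc1O | starting material
7 | (1S,2S)-1-hydroxy-2-(3,5-diisopropoxyphenyl)-4,6-diisopropoxyindan-3-ylium, ion pair with the catalyst anion | O[C@@H]1c2cc(OC(C)C)cc(OC(C)C)c2[CH+][C@H]1c1cc(OC(C)C)cc(OC(C)C)c1 | intermediate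
8 | (1S,2S,3S)-2-(3,5-diisopropoxyphenyl)-3-(4-hydroxy-3-methoxyphenyl)-4,6-diisopropoxyindan-1-ol (1,2-trans, 2,3-trans) | O[C@@H]1c2cc(OC(C)C)cc(OC(C)C)c2[C@H](c2ccc(O)c(OC)c2)[C@H]1c1cc(OC(C)C)cc(OC(C)C)c1 | intermediate
9 | (1S,2S,3S)-2-(3,5-diisopropoxyphenyl)-3-(4-isopropoxy-3-methoxyphenyl)-4,6-diisopropoxyindan-1-ol | O[C@@H]1c2cc(OC(C)C)cc(OC(C)C)c2[C@H](c2ccc(OC(C)C)c(OC)c2)[C@H]1c1cc(OC(C)C)cc(OC(C)C)c1 | intermediate
10 | (2S,3S)-2-(3,5-diisopropoxyphenyl)-3-(4-isopropoxy-3-methoxyphenyl)-4,6-diisopropoxyindan-1-one (2,3-trans) | O=C1c2cc(OC(C)C)cc(OC(C)C)c2[C@H](c2ccc(OC(C)C)c(OC)c2)[C@H]1c1cc(OC(C)C)cc(OC(C)C)c1 | intermediate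
11 | 4-bromo-2-methoxyphenol | COc1cc(Br)ccc1O | starting material
12 | 4-bromo-2-methoxy-1-(propan-2-yloxy)benzene | COc1cc(Br)ccc1OC(C)C | intermediate
13 | [(4-isopropoxy-3-methoxyphenyl)methyl]trimethylsilane | COc1cc(C[Si](C)(C)C)ccc1OC(C)C | intermediate
14 | [(4-isopropoxy-3-methoxyphenyl)(trimethylsilyl)methyl]lithium (configurationally labile) | COc1cc(C([Li])[Si](C)(C)C)ccc1OC(C)C | intermediate
15 | (1R,2S,3S)-1-[(4-isopropoxy-3-methoxyphenyl)(trimethylsilyl)methyl]-2-(3,5-diisopropoxyphenyl)-3-(4-isopropoxy-3-methoxyphenyl)-4,6-diisopropoxyindan-1-ol; hydroxyl cis to ring B; mixture of epimers at the silyl-bearing carbon, left undefined | COc1cc(C([Si](C)(C)C)[C@]2(O)c3cc(OC(C)C)cc(OC(C)C)c3[C@H](c3ccc(OC(C)C)c(OC)c3)[C@H]2c2cc(OC(C)C)cc(OC(C)C)c2)ccc1OC(C)C | intermediate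
16 | hexa-O-isopropylgnetulin, (2S,3S), E alkene | COc1cc(/C=C2/c3cc(OC(C)C)cc(OC(C)C)c3[C@H](c3ccc(OC(C)C)c(OC)c3)[C@H]2c2cc(OC(C)C)cc(OC(C)C)c2)ccc1OC(C)C | intermediate
17 | gnetulin, (2S,3S), E alkene | COc1cc(/C=C2/c3cc(O)cc(O)c3[C@H](c3ccc(O)c(OC)c3)[C@H]2c2cc(O)cc(O)c2)ccc1O | target

## Step count and risks

Total step count: 12. Longest linear sequence: 9 steps (steps 1, 2, 4, 5, 6, 7, 10, 11, 12); step 3 and steps 8 and 9 are branches.

**Step 5 (key step, proposed new method).**
- What may go wrong: poor enantiofacial control, because the stereo-determining bond forms at an alkene carbon remote from the hydrogen-bonded carbonyl. Less likely are capture of the cation through the guaiacol position para to methoxy, proton loss from the cation, or intermolecular hydroxyalkylation of guaiacol.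
- Fallback (known chemistry, racemic series with resolution): 5 and 6 are combined under an achiral Lewis acid (BF3·OEt2, CH2Cl2, −40 °C), the established racemic mode of Prins and Friedel–Crafts cascades. This gives 8 together with its mirror image, the (1R,2R,3R)-indanol F1. Steps 6 and 7 applied to the racemate give 9 with the (1R,2R,3R)-isopropyl ether F2 and then 10 with the (2R,3R)-ketone F3. At the ketone, where the C1 epimers have converged, the enantiomers are separated by preparative chromatography on a chiral stationary phase, and the route is rejoined at 10.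

**Step 10.**
- What may go wrong: deprotonation of the acidic C2–H of 10 by the bulky, basic carbanion in place of addition, or metalation of 13 on the ring next to an alkoxy group in place of the benzylic position.
- Fallback (reductive carbonyl coupling, no base): bromide 12 is converted by bromine–lithium exchange (n-BuLi, THF, −78 °C) and quenching with DMF into 4-isopropoxy-3-methoxybenzaldehyde F4. A crossed McMurry coupling of 10 with an excess of F4 (TiCl4, Zn, pyridine, THF, reflux; low-valent titanium) joins C1 and C8 directly as the alkene. After the iodine equilibration of step 11 the route is rejoined at 16, with 14 and 15 bypassed.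

**Step 11.**
- What may go wrong: unselective alkene geometry from the mixed configuration at the silyl-bearing carbon if the iodine equilibration is slow or incomplete, or migration of the double bond into the ring under traces of HI.
- Fallback (stereospecific eliminations in place of equilibration): the two epimers of 15 are separated by chromatography. The epimer F5, whose syn-elimination places ring D on the C2 side, is treated with KH in THF. The other epimer F6 is treated with BF3·OEt2 in CH2Cl2 at −78 °C for anti-elimination. Both converge on the E alkene and rejoin the route at 16.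

**Step 4.**
- What may go wrong: slow oxidative addition and insertion at the bromide flanked by the formyl and isopropoxy groups, so that hydrodebromination or styrene oligomerisation competes.
- Fallback (transmetalation in place of alkene insertion): styrene 4 undergoes cross-metathesis with vinylboronic acid pinacol ester (second-generation Grubbs catalyst, CH2Cl2, 40 °C) to give the (E)-styrylboronate F7. Suzuki–Miyaura coupling of F7 with 3 (Pd(OAc)2, SPhos, K3PO4, toluene/H2O, 80 °C) rejoins the route at 5.

## Further compounds

F1 | step 5 | (1R,2R,3R)-2-(3,5-diisopropoxyphenyl)-3-(4-hydroxy-3-methoxyphenyl)-4,6-diisopropoxyindan-1-ol (enantiomer of 8) | O[C@H]1c2cc(OC(C)C)cc(OC(C)C)c2[C@@H](c2ccc(O)c(OC)c2)[C@@H]1c1cc(OC(C)C)cc(OC(C)C)c1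
F2 | step 5 | (1R,2R,3R)-2-(3,5-diisopropoxyphenyl)-3-(4-isopropoxy-3-methoxyphenyl)-4,6-diisopropoxyindan-1-ol (enantiomer of 9) | O[C@H]1c2cc(OC(C)C)cc(OC(C)C)c2[C@@H](c2ccc(OC(C)C)c(OC)c2)[C@@H]1c1cc(OC(C)C)cc(OC(C)C)c1
F3 | step 5 | (2R,3R)-2-(3,5-diisopropoxyphenyl)-3-(4-isopropoxy-3-methoxyphenyl)-4,6-diisopropoxyindan-1-one (enantiomer of 10) | O=C1c2cc(OC(C)C)cc(OC(C)C)c2[C@@H](c2ccc(OC(C)C)c(OC)c2)[C@@H]1c1cc(OC(C)C)cc(OC(C)C)c1
F4 | step 10 | 4-isopropoxy-3-methoxybenzaldehyde | COc1cc(C=O)ccc1OC(C)C
F5 | step 11 | epimer of 15 that gives the E alkene by syn-elimination | COc1cc([C@@H]([Si](C)(C)C)[C@]2(O)c3cc(OC(C)C)cc(OC(C)C)c3[C@H](c3ccc(OC(C)C)c(OC)c3)[C@H]2c2cc(OC(C)C)cc(OC(C)C)c2)ccc1OC(C)C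
F6 | step 11 | epimer of 15 that gives the E alkene by anti-elimination | COc1cc([C@H]([Si](C)(C)C)[C@]2(O)c3cc(OC(C)C)cc(OC(C)C)c3[C@H](c3ccc(OC(C)C)c(OC)c3)[C@H]2c2cc(OC(C)C)cc(OC(C)C)c2)ccc1OC(C)C
F7 | step 4 | 2-[(E)-2-(3,5-diisopropoxyphenyl)ethenyl]-4,4,5,5-tetramethyl-1,3,2-dioxaborolane | CC(C)Oc1cc(/C=C/B2OC(C)(C)C(C)(C)O2)cc(OC(C)C)c1
A1 | alternative 1 | tetra-O-isopropylgnetulin with free C4 and C6 hydroxyls | COc1cc(/C=C2/c3cc(O)cc(O)c3[C@H](c3ccc(OC(C)C)c(OC)c3)[C@H]2c2cc(OC(C)C)cc(OC(C)C)c2)ccc1OC(C)C
A2 | alternative 1 | 2-[(E)-4-isopropoxy-3-methoxybenzylidene]-3-(3,5-diisopropoxyphenyl)-4-(4-isopropoxy-3-methoxyphenyl)-5-(3-oxobutanoyl)cyclopentan-1-one (aryl groups trans, C5 undefined) | COc1cc(/C=C2/C(=O)C(C(=O)CC(C)=O)[C@H](c3ccc(OC(C)C)c(OC)c3)[C@H]2c2cc(OC(C)C)cc(OC(C)C)c2)ccc1OC(C)C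
A3 | alternative 2 | C4-boryl penta-O-isopropyl indane (pinacol boronate at C4) | COc1cc(/C=C2/c3cc(OC(C)C)cc(B4OC(C)(C)C(C)(C)O4)c3[C@H](c3ccc(OC(C)C)c(OC)c3)[C@H]2c2cc(OC(C)C)cc(OC(C)C)c2)ccc1OC(C)C
A4 | alternative 2 | 4-isopropoxy-2-pyranone tethered at its C6 through C1, C2 and C3 to an alkynyl pinacol boronate | COc1cc(/C=C(/C2=CC(OC(C)C)=CC(=O)O2)[C@H](c2cc(OC(C)C)cc(OC(C)C)c2)[C@H](C#CB2OC(C)(C)C(C)(C)O2)c2ccc(OC(C)C)c(OC)c2)ccc1OC(C)C
A5 | alternative 3 | trans-(2S,3S)-2,3-diaryl-4,6-diisopropoxyindan-1-one (identical with 10) | O=C1c2cc(OC(C)C)cc(OC(C)C)c2[C@H](c2ccc(OC(C)C)c(OC)c2)[C@H]1c1cc(OC(C)C)cc(OC(C)C)c1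
A6 | alternative 3 | (E)-1,2-bis(3,5-diisopropoxyphenyl)-3-(4-isopropoxy-3-methoxyphenyl)prop-2-en-1-one | O=C(c1cc(OC(C)C)cc(OC(C)C)c1)/C(c1cc(OC(C)C)cc(OC(C)C)c1)=C/c1ccc(OC(C)C)c(OC)c1
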